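## Structural features

The target is a 1H-indole, a benzene ring fused to a pyrrole ring across C3a–C7a, and it has no stereocentre, so every problem is one of position. The pyrrole ring carries bromine at C3 and is free at N1 and C2. The benzo ring carries four neighbouring substituents in the order C7a–N1, C7–Br, C6–OMe, C5–Br, with C4 as its single CH. The fragile part is the 3-bromoindole unit (sensitive to acid, light and oxidants, easily debrominated), so C3–Br should be made last; once in place, the C–Br bonds also rule out zerovalent-metal catalysis, halogen–metal exchange and hydrogenolysis. The real difficulty is the benzo ring: a methoxy group flanked by two bromines, one of them next to the ring-fusion nitrogen, is awkward to reach by substitution of a preformed indole. The key step uses the fact that the edge C7a(N)–C7(Br)–C6(OMe)–C5(Br) is the C3–C4–C5–C6 edge of a 3-amino-4,6-dibromo-5-methoxypyridazine, that C3a and C4–H are the internal and terminal carbons of an alkyne, and that N1–C2–C3 can be the tether between them. The mapping was checked atom by atom (diazine C3→C7a, C4→C7, C5→C6, C6→C5, internal alkyne carbon→C3a, terminal CH→C4): precursor 7 and cycloaddition product 9 agree with it and with the target, so neither structure needs correction. The 3-amino-5-methoxypyridazine core has only two ring hydrogens, at C4 and C6, so both diazine bromines can be put in by exhaustive substitution with no regiochemical choice.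

## Logic of the disconnections

12 ⇒ 11. The C3–Br bond is cut. C3 is the most nucleophilic carbon of the indole and its bromide is the most labile bond in the molecule, so it belongs at the end. This keeps the sensitive unit out of every earlier intermediate. The forward step must stop at monobromination without attack at C2; the benzo ring is already safe because C5 and C7 are blocked and C4 is meta to both donors.

11 ⇒ 10. No skeletal bond is cut; the C2=C3 unsaturation is removed. The cycloaddition necessarily delivers an indoline because the tether carbons are sp3. The forward step is a dehydrogenation that must leave the aryl bromides alone, and it is placed after N-deprotection because an N-acyl indoline resists mild oxidants.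

10 ⇒ 9. The N1–acyl bond is restored. The electron-withdrawing acyl group is what lets the cycloaddition run, so it has to be present in the product of that step. The forward demand is a cleavage mild enough for two aryl bromides and an aryl ether.

9 ⇒ 7 (through 8). C3a–C7a and C4–C5 are cut and N2 is re-inserted between C7a and C5. Both rings open at once, and a bicyclic tetrasubstituted arene becomes a monocyclic diazine with an acyclic chain. All four benzo substituents are then already on the diazine, so no arene substitution is needed after ring formation. The forward step is a thermal [4+2] cycloaddition on a diazine that carries one donor, so it needs N-acyl activation and a high temperature.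

7 ⇒ 5 + 6. The N–C(O) bond is cut. The acyl group goes on last because the free N–H is needed as a donor for the brominations and because the resulting amide is hydrolytically labile. The forward step must acylate a hindered, weakly nucleophilic nitrogen.

5 ⇒ 3 (through 4). Both diazine C–Br bonds (C6–Br, C4–Br) are cut. They replace the only two ring hydrogens, each activated ortho or para by the amino and methoxy groups. The gain is a halogen-free diazine one step from catalogue compounds. The forward step is a double electrophilic substitution on a diazine in the presence of a terminal alkyne and an N–H.

3 ⇒ 1 + 2. The C3–N bond is cut. With a single halide on the ring there is nothing to select, and both partners are bought. The forward demand is displacement at a mono-chloro diazine, which needs heat, while the methoxy group stays in place.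

## Other disconnections considered

Alternative 1: The cut goes through C7–C7a and C3a–C4, so the benzo ring is built onto a preformed pyrrole. In the forward sense 3-nitro-1-tosylpyrrole A1 would serve as dienophile towards (E)-1-methoxy-3-(trimethylsilyloxy)buta-1,3-diene A2 in hot toluene. The nucleophilic CH2 terminus of A2 should bond to C2 of A1 (β to the nitro group), and elimination of the nitro and methoxy groups with desilylation on acidic work-up would give 1-tosyl-1H-indol-6-ol A3.

- **In favour:** oxygen is placed at C6 by polarity matching alone. The indole oxidation level is reached directly, which is better than the chosen plan (it passes through an indoline and spends a step on dehydrogenation). Nothing near 200 °C is required. The phenol of A3 could then direct two brominations to its ortho positions C5 and C7 (its para position is the ring fusion), followed by O-methylation, removal of the sulfonyl group and C3 bromination.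
- **Against:** a nitropyrrole is aromatic and a reluctant dienophile, so the intermolecular cycloaddition would probably need a large excess of diene and long heating in a closed vessel. A1 must itself be made in two steps (N-sulfonylation, nitration with isomer separation) from the parent heterocycle. Three of the four benzo substituents would go in after the ring exists, so the pattern depends on the phenol ring out-competing C3 of the N-sulfonyl pyrrole ring for the bromonium source.
- **Comparison:** on structure the chosen plan is stronger, since 7 holds every benzo substituent before the ring is formed. On mechanism both are [4+2]/aromatising-elimination sequences, but the chosen one is intramolecular and locked by its tether, whereas this one relies on frontier-orbital polarity. On step economy the two are about equal, roughly seven steps each.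

Alternative 2: The cut is N1–C2 together with C3–Br; the pyrrole ring is closed onto an alkyne and the C3 bromine arrives in the same event. In the forward sense 2,4-dibromo-3-methoxy-6-[(trimethylsilyl)ethynyl]aniline A5 would be treated with about three equivalents of CuBr2 (divalent copper) in warm DMSO. 5-endo-dig attack of the amine nitrogen on the copper-activated alkyne forms N1–C2, and bromination of the C3–copper species would give 3,5,7-tribromo-6-methoxy-2-(trimethylsilyl)-1H-indole A6, which still has to lose silicon.

- **In favour:** A5 should be available in two steps from 2-iodo-5-methoxyaniline A4 (Sonogashira coupling, then exhaustive bromination at the two positions ortho and para to nitrogen, both ortho to the methoxy group). The whole route would be about four steps, clearly better than the chosen seven. It needs no high temperature and no separate C3 bromination. It fixes the benzo pattern before ring closure by exhaustive substitution, so on structural logic it is the equal of the chosen plan.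
- **Against:** the nitrogen of A5 is flanked by an ortho bromine on an electron-poor ring and is a weak nucleophile for aminocupration. Silylalkynes are slow in 5-endo-dig closures and may lose silicon or be brominated at the alkyne terminus under copper halide in DMSO. Protodesilylation of A6 at C2 would have to spare the acid- and fluoride-sensitive C3–Br bond.
- **Comparison:** on mechanism this is a metal-mediated anti-aminometalation/halogenation against a pericyclic cascade. Neither key step has precedent on its exact substrate. The copper step fits its known substrate class less well (primary amine, silyl alkyne, ortho halogen), while the diazine cycloaddition mainly risks needing more heat.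

Alternative 3: The cut is N1–C7a, made by C–H amination of an aryl ring. In the forward sense 3,5-dibromo-4-methoxybenzaldehyde A7 would be condensed with methyl azidoacetate A8 to methyl (Z)-2-azido-3-(3,5-dibromo-4-methoxyphenyl)acrylate A9. Thermolysis of A9 in refluxing xylene would generate a vinyl nitrene (in equilibrium with its 2H-azirine) that attacks an ortho carbon to give methyl 5,7-dibromo-6-methoxy-1H-indole-2-carboxylate A10 (Hemetsberger indole synthesis).

- **In favour:** the aryl ring of A9 is symmetric, so both ortho positions lead to the same product and no regiochemical question arises; this equals the chosen plan in fixing the pattern beforehand and is arguably simpler. A7 already holds Br/OMe/Br. The indole oxidation level is reached directly. The temperature is about 140 °C instead of 200 °C. With ester hydrolysis, decarboxylation and C3 bromination the route is about five steps, better than the chosen plan by about two.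
- **Against:** A8 and A9 are low-molecular-weight organic azides that are handled and then deliberately decomposed with gas evolution, which runs against the aim of a safe route. The C2 carboxyl group is not in the target, and its removal from an indole-2-carboxylic acid usually calls for copper-mediated heating near 200 °C, where aryl bromides can be reduced or coupled. The condensation leading to A9 is prone to side reactions.
- **Comparison:** on mechanism this is nitrene C–H insertion against cycloaddition; both are thermal, unimolecular and driven by gas extrusion, but 7 is not an energetic compound. This alternative is the better on step count and regiochemical certainty; the chosen plan is the better on safety and needs no late defunctionalisation.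

Key step: step 4

Remarks on the chemistry:
- 1, 2 and 6 are taken as catalogue compounds and used as bought.
- The first bromine of step 2 is assumed to enter at C6, para to the amino nitrogen; since both ring hydrogens are replaced, the product does not depend on this order.
- The way to 7 uses no hydrazine, phosphorus oxyhalide, azide or elemental bromine, and step 4 is run dilute at atmospheric pressure with the gas vented.

## Route

Step 1
Reactants: 1 3-chloro-5-methoxypyridazine; 2 but-3-yn-1-amine
Product: 3 N-(but-3-yn-1-yl)-5-methoxypyridazin-3-amine
Conditions: 2 (3 equiv), iPr2NEt (2 equiv), n-BuOH, reflux (118 °C), 24–48 h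
Reagents that add atoms: none
Why: Addition–elimination (SNAr) at C3 of a π-deficient 1,2-diazine; the negative charge of the adduct falls on N2, C4 and C6, none of which bears the methoxy donor, and with one halide on the ring there is no regiochemical choice. The C5–OMe bond is a vinylogous imidate and a much poorer leaving group than chloride, and the alkyne is a spectator.

Step 2
Reactants: 3 N-(but-3-yn-1-yl)-5-methoxypyridazin-3-amine
Product: 5 4,6-dibromo-N-(but-3-yn-1-yl)-5-methoxypyridazin-3-amine, via 6-bromo monobromide 4 (not isolated)
Conditions: NBS (2.1 equiv), MeCN, 0 → 40 °C, dark; Na2S2O3 quench
Reagents that add atoms: N-bromosuccinimide, O=C1CCC(=O)N1Br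
Why: Electrophilic aromatic bromination of an aminodiazine, the same reaction type as the exhaustive NBS bromination of aminopyrazine at its ortho and para positions; the amino and methoxy donors jointly activate exactly the two ring CH positions (C6 para/ortho, then C4 ortho/ortho). NBS without AgNO3 or added base should leave the terminal alkyne alone, and N-bromination of the secondary amine is reversible and passes bromine on to the ring.

Step 3
Reactants: 5 4,6-dibromo-N-(but-3-yn-1-yl)-5-methoxypyridazin-3-amine; 6 trifluoroacetic anhydride
Product: 7 N-(but-3-yn-1-yl)-N-(4,6-dibromo-5-methoxypyridazin-3-yl)-2,2,2-trifluoroacetamide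
Conditions: 6 (2 equiv), pyridine (3 equiv), DMAP (0.1 equiv), CH2Cl2, 0 °C → rt; non-aqueous work-up, used at once
Reagents that add atoms: none
Why: N-acylation with a very reactive acyl donor, chosen because the nitrogen is hindered by the C4 bromine and weakly nucleophilic; any kinetic acylation at ring N2 should pass to the exocyclic nitrogen, which restores the aromatic diazine. The product is an activated amide, hence the dry work-up and immediate use.

Step 4
Reactants: 7 N-(but-3-yn-1-yl)-N-(4,6-dibromo-5-methoxypyridazin-3-yl)-2,2,2-trifluoroacetamide
Product: 9 1-(5,7-dibromo-6-methoxyindolin-1-yl)-2,2,2-trifluoroethan-1-one, via diazabicyclo[2.2.2]octatriene cycloadduct 8 (not isolated)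
Conditions: 1,3,5-triisopropylbenzene (0.02 M, degassed), 200–230 °C, Ar, condenser open to a bubbler, 12–24 h
Reagents that add atoms: none
Why: This is an intramolecular inverse-electron-demand Diels–Alder reaction: the tethered alkyne (2π) adds suprafacially across C3 and C6 of the diazine (4π, its LUMO lowered by the ring nitrogens, the two bromines and the N-acyl group, which also keeps the nitrogen lone pair out of the ring), forming C3a–C7a and C4–C5 in one concerted event to give the bridged adduct 8. Cycloreversion of 8 then expels N2 irreversibly and leaves the benzene ring of 9; the closest known reaction type is the thermal alkyne–1,2-diazine cycloaddition of N-acyl 3-(alkynylamino)pyridazines to N-acylindolines, applied here to a more heavily substituted diazine. The five-membered ring closes through the N–CH2–CH2 tether in a 5-exo-dig sense with respect to the alkyne (internal alkyne carbon onto diazine C3), and the six-membered carbocycle is closed by the [4+2] event itself and unmasked by the retro-[4+2] loss of the N=N bridge. No stereocentre is created in 9: the two bridgehead centres of 8 are fixed relative to each other by the bicycle and both vanish on aromatisation. The step needs regiocontrol (C4 as the only ring CH), and the three-atom tether secures it, because the internal alkyne carbon can reach only C3 and the terminal CH therefore goes to C6, while the other 1,4-pairs of the diazine (C4/N1, C5/N2) are out of reach. It also needs the cycloaddition to outrun thermal decay, which is helped by the perpendicular N-acyl rotamer enforced by the C4 bromine and N2 (chain held over the ring face), by high dilution, and by an argon-swept open system from which N2 escapes without pressure build-up.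

Step 5
Reactants: 9 1-(5,7-dibromo-6-methoxyindolin-1-yl)-2,2,2-trifluoroethan-1-one
Product: 10 5,7-dibromo-6-methoxyindoline
Conditions: K2CO3 (0.5 equiv), MeOH, rt
Reagents that add atoms: none
Why: Base-catalysed methanolysis of a trifluoroacetanilide-type amide; the CF3 group and the twist imposed by the C7 bromine make the carbonyl highly electrophilic, so mild carbonate should suffice and the aryl bromides and the ether are not touched.

Step 6
Reactants: 10 5,7-dibromo-6-methoxyindoline
Product: 11 5,7-dibromo-6-methoxy-1H-indole
Conditions: activated MnO2 (10 equiv), CH2Cl2, rt
Reagents that add atoms: none
Why: Heterogeneous dehydrogenation of an indoline to an indole with activated MnO2, driven by aromatisation of the pyrrole ring; it is run on the free N–H compound because N-acylindolines resist, and C–Br and OMe are inert to the oxidant.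

Step 7
Reactants: 11 5,7-dibromo-6-methoxy-1H-indole
Product: 12 3,5,7-tribromo-6-methoxy-1H-indole
Conditions: NBS (1.0 equiv), DMF, 0 °C, dark
Reagents that add atoms: N-bromosuccinimide, O=C1CCC(=O)N1Br
Why: Electrophilic substitution at C3, the enamine-like and most nucleophilic carbon of indole; C5 and C7 are blocked and C4 is meta to both donors, so one equivalent at 0 °C should stop at the monobromide without attack at C2. The two benzo bromines make the product less labile than a simple 3-bromoindole; it is kept cold and dark.

## Compound list

1 | 3-chloro-5-methoxypyridazine | COc1cnnc(Cl)c1 | starting material
2 | but-3-yn-1-amine | C#CCCN | starting material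
3 | N-(but-3-yn-1-yl)-5-methoxypyridazin-3-amine | COc1cnnc(NCCC#C)c1 | intermediate
4 | 6-bromo-N-(but-3-yn-1-yl)-5-methoxypyridazin-3-amine | COc1cc(NCCC#C)nnc1Br | intermediate (not isolated)
5 | 4,6-dibromo-N-(but-3-yn-1-yl)-5-methoxypyridazin-3-amine | COc1c(Br)c(NCCC#C)nnc1Br | intermediate
6 | trifluoroacetic anhydride | O=C(OC(=O)C(F)(F)F)C(F)(F)F | starting material
7 | N-(but-3-yn-1-yl)-N-(4,6-dibromo-5-methoxypyridazin-3-yl)-2,2,2-trifluoroacetamide | O=C(N(CCC#C)c1nnc(Br)c(OC)c1Br)C(F)(F)F | intermediate
8 | bridged [4+2] adduct: 2,3-diazabicyclo[2.2.2]octa-2,5,7-triene with Br on C4 and C6, OMe on C5, H on C8 and an N(COCF3)–CH2–CH2 chain joining bridgehead C1 to C7 (racemic; the two bridgehead configurations are fixed relative to each other by the bicycle) | O=C(C(F)(F)F)N1CCC2=CC3(Br)N=NC12C(Br)=C3OC | intermediate (not isolated)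
9 | 1-(5,7-dibromo-6-methoxyindolin-1-yl)-2,2,2-trifluoroethan-1-one | O=C(N1CCc2cc(Br)c(OC)c(Br)c21)C(F)(F)F | intermediate
10 | 5,7-dibromo-6-methoxyindoline | COc1c(Br)cc2c(c1Br)NCC2 | intermediate
11 | 5,7-dibromo-6-methoxy-1H-indole | COc1c(Br)cc2cc[nH]c2c1Br | intermediate
12 | 3,5,7-tribromo-6-methoxy-1H-indole | COc1c(Br)cc2c(Br)c[nH]c2c1Br | target

## Step count and least certain steps

Total steps: 7. Longest linear sequence: 7 steps (1 → 12); 2 and 6 enter as bought reagents.

Step 4 (key step). The cycloaddition may be too slow, because the C5 methoxy group raises the diazine LUMO and the ring is fully substituted. Thermal loss of the trifluoroacetyl group (which regenerates the unreactive free amine), C–Br cleavage or O-to-N methyl transfer could then outpace ring formation. The fallback moves the ring transformation ahead of the brominations; it sets out from 3 and comes back at 10.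
- 3 would be acylated with 6 as in step 3 to give N-(but-3-yn-1-yl)-2,2,2-trifluoro-N-(5-methoxypyridazin-3-yl)acetamide F1, a mono-donor N-acyl aminopyridazine close to the established substrates.
- Thermolysis in triisopropylbenzene should pass through the bridged diazabicyclo[2.2.2]octatriene adduct F2 to 2,2,2-trifluoro-1-(6-methoxyindolin-1-yl)ethan-1-one F3.
- K2CO3 in MeOH would free 6-methoxyindoline F4.
- NBS (2 equiv, MeCN, −10 °C) would brominate first para to nitrogen to give 5-bromo-6-methoxyindoline F5 and then at C7, giving 10. Both positions are ortho to the methoxy group and C4 is meta to both donors, so the pattern is set by ordinary directing effects.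

Step 2. The second substitution may stall once the first bromine has deactivated the ring (the position next to the ring nitrogen is the less certain one). Forcing it invites attack of the bromonium source on the terminal alkyne or oxidation at the N–H. The fallback brings the C6 bromine in by deoxybromination; it sets out from 2 and comes back at 4.
- Catalogue 4-bromo-1,2-dihydropyridazine-3,6-dione F6 would be heated with POBr3 (110 °C, ice quench) to give 3,4,6-tribromopyridazine F7.
- NaOMe (NaOCH3, 1 equiv, MeOH, 0 °C) should displace the most electrophilic C4 bromide to give 3,6-dibromo-4-methoxypyridazine F8.
- 2 (iPr2NEt, n-BuOH, 90 °C) should then attack F8 at C6, the carbon remote from the methoxy group, because attack next to it would put negative charge on the oxygen-bearing carbon. This gives 4.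
- One equivalent of NBS then only has to brominate C4, ortho to the amino group, to reach 5.

This detour also replaces step 1, at the cost of two extra steps and the use of POBr3.

Step 3. Acylation of the hindered, weakly nucleophilic nitrogen may be incomplete, and the twisted, activated trifluoroacetamide may be hydrolysed during isolation or lose its acyl group early in step 4. The fallback changes the activating group to a carbamate; it sets out from 5 and comes back at 10.
- 5 would be deprotonated at nitrogen with LiN(SiMe3)2 (1.05 equiv, THF, −78 °C; the N–H is far more acidic than the alkyne C–H) and quenched with methyl chloroformate to give methyl (but-3-yn-1-yl)(4,6-dibromo-5-methoxypyridazin-3-yl)carbamate F9.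
- Thermolysis as in step 4 should pass through the bridged adduct F10 to methyl 5,7-dibromo-6-methoxyindoline-1-carboxylate F11.
- KOH in MeOH/H2O at reflux would cleave the carbamate with decarboxylation to give 10.

The deprotection is harsher than for the trifluoroacetamide, but the ring has no group that would activate its bromides towards hydroxide.

Step 1. Displacement at the mono-chloro diazine may be sluggish. At the temperature it needs, the volatile amine leaves the solution and attack at C5 with loss of methoxide begins to compete. The fallback activates the electrophile by halogen exchange; it sets out from 1 and comes back at 3.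
- 1 would be treated with anhydrous Me4NF (DMF, rt) to give 3-fluoro-5-methoxypyridazine F12.
- 2 (iPr2NEt, DMSO, 50–60 °C) should then displace fluoride to give 3, because the addition step is much faster at a C–F carbon.

## Further compounds

F1 | step 4 | N-(but-3-yn-1-yl)-2,2,2-trifluoro-N-(5-methoxypyridazin-3-yl)acetamide | O=C(N(CCC#C)c1cc(OC)cnn1)C(F)(F)F
F2 | step 4 | bridged [4+2] adduct of F1: 2,3-diazabicyclo[2.2.2]octa-2,5,7-triene with OMe on C5 and an N(COCF3)–CH2–CH2 chain joining C1 to C7 (racemic, not isolated) | O=C(C(F)(F)F)N1CCC2=CC3N=NC12C=C3OC
F3 | step 4 | 2,2,2-trifluoro-1-(6-methoxyindolin-1-yl)ethan-1-one | O=C(N1CCc2ccc(OC)cc21)C(F)(F)F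
F4 | step 4 | 6-methoxyindoline | COc1ccc2c(c1)NCC2
F5 | step 4 | 5-bromo-6-methoxyindoline (not isolated) | COc1cc2NCCc2cc1Br
F6 | step 2 | 4-bromo-1,2-dihydropyridazine-3,6-dione (bought) | O=C1NNC(=O)C(Br)=C1
F7 | step 2 | 3,4,6-tribromopyridazine | Brc1cc(Br)c(Br)nn1
F8 | step 2 | 3,6-dibromo-4-methoxypyridazine | COc1cc(Br)nnc1Br
F9 | step 3 | methyl (but-3-yn-1-yl)(4,6-dibromo-5-methoxypyridazin-3-yl)carbamate | COC(=O)N(CCC#C)c1nnc(Br)c(OC)c1Br
F10 | step 3 | bridged [4+2] adduct of F9: 2,3-diazabicyclo[2.2.2]octa-2,5,7-triene with Br on C4 and C6, OMe on C5 and an N(CO2Me)–CH2–CH2 chain joining C1 to C7 (racemic, not isolated) | COC(=O)N1CCC2=CC3(Br)N=NC12C(Br)=C3OC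
F11 | step 3 | methyl 5,7-dibromo-6-methoxyindoline-1-carboxylate | COC(=O)N1CCc2cc(Br)c(OC)c(Br)c21
F12 | step 1 | 3-fluoro-5-methoxypyridazine | COc1cnnc(F)c1
A1 | alternative 1 | 3-nitro-1-tosylpyrrole | Cc1ccc(cc1)S(=O)(=O)n1ccc(c1)[N+](=O)[O-]
A2 | alternative 1 | (E)-1-methoxy-3-(trimethylsilyloxy)buta-1,3-diene | CO/C=C/C(=C)O[Si](C)(C)C
A3 | alternative 1 | 1-tosyl-1H-indol-6-ol | Cc1ccc(cc1)S(=O)(=O)n1ccc2ccc(O)cc21
A4 | alternative 2 | 2-iodo-5-methoxyaniline | COc1ccc(I)c(N)c1
A5 | alternative 2 | 2,4-dibromo-3-methoxy-6-[(trimethylsilyl)ethynyl]aniline | COc1c(Br)cc(C#C[Si](C)(C)C)c(N)c1Br
A6 | alternative 2 | 3,5,7-tribromo-6-methoxy-2-(trimethylsilyl)-1H-indole | COc1c(Br)cc2c(Br)c([Si](C)(C)C)[nH]c2c1Br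
A7 | alternative 3 | 3,5-dibromo-4-methoxybenzaldehyde | COc1c(Br)cc(C=O)cc1Br
A8 | alternative 3 | methyl azidoacetate | COC(=O)CN=[N+]=[N-]
A9 | alternative 3 | methyl (Z)-2-azido-3-(3,5-dibromo-4-methoxyphenyl)acrylate | [N-]=[N+]=N/C(C(=O)OC)=C\c1cc(Br)c(OC)c(Br)c1
A10 | alternative 3 | methyl 5,7-dibromo-6-methoxy-1H-indole-2-carboxylate | COC(=O)c1cc2cc(Br)c(OC)c(Br)c2[nH]1
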